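**Retrosynthetic overview**
1. The C–S bond is made last: target 11 comes from terminal alkene 10 by radical anti-Markovnikov addition of methanethiol, so sulfur never meets the methylating agent or the Rh catalyst.
2. 10 comes from 4-hydroxy-2-pyranone 9 by O-methylation; 9 comes from 3,5-diketo ester 8 by lactonisation (the only ring, formed once).
3. Key C–C bond (C5–C6 of the pyranone): 8 comes from the γ-carbanion of the dianion of methyl 2-methoxy-3-oxopentanoate 6 and Weinreb amide 3, an intermolecular Claisen-type acylation.
4. 6 comes from methyl 3-oxopentanoate 4 by diazo transfer and Rh-catalysed O–H insertion of methanol; 3 comes from undec-10-enoic acid 1.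

Assumption: the target has no stereocentre and no stereogenic double bond, so it is one achiral compound; the stereocentres of 6 and 8 (racemic or diastereomer mixtures) are erased when the pyranone forms.

**Route**

Step 1
Reactants: 1 undec-10-enoic acid
Product: 3 N-methoxy-N-methylundec-10-enamide, via 1-(undec-10-enoyl)imidazole 2 (not isolated)
Conditions: CDI (1.1 equiv), CH2Cl2, rt, 1 h; then MeNHOMe·HCl (1.2 equiv), rt, 12 h
Reagents that add atoms: N,O-dimethylhydroxylamine hydrochloride, CNOC.Cl; 1,1'-carbonyldiimidazole, O=C(n1ccnc1)n1ccnc1 (its imidazole is carried only in 2)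
Why: Acyl-imidazolide activation followed by amine acylation gives the Weinreb amide cleanly, and the terminal alkene is inert.

Step 2
Reactants: 4 methyl 3-oxopentanoate
Product: 5 methyl 2-diazo-3-oxopentanoate
Conditions: p-ABSA (1.1 equiv), Et3N (1.5 equiv), MeCN, 0 °C to rt
Reagents that add atoms: 4-acetamidobenzenesulfonyl azide, CC(=O)Nc1ccc(cc1)S(=O)(=O)N=[N+]=[N-]
Why: Regitz diazo transfer to the activated methylene of a β-keto ester is fast and high-yielding.

Step 3
Reactants: 5 methyl 2-diazo-3-oxopentanoate
Product: 6 methyl 2-methoxy-3-oxopentanoate (racemic)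
Conditions: Rh2(OAc)4 (1 mol %), MeOH (5 equiv), 1,2-dichloroethane, 70 °C
Reagents that add atoms: methanol, CO
Why: Rh(II)-carbenoid O–H insertion into methanol puts the future C3 methoxy group on the carbon between the two carbonyls; the new stereocentre is racemic and is destroyed in step 5.

Step 4
Reactants: 6 methyl 2-methoxy-3-oxopentanoate (1.5 equiv); 3 N-methoxy-N-methylundec-10-enamide (1.0 equiv)
Product: 8 methyl 2-methoxy-4-methyl-3,5-dioxopentadec-14-enoate, via dilithium bis-enolate 7 (not isolated)
Conditions: LDA (2.2 equiv per 6), THF, −78 to 0 °C, 30 min; then 3, −78 to 0 °C, 2 h; aq. NH4Cl / 1 M HCl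
Reagents that add atoms: lithium diisopropylamide, [Li+].CC(C)[N-]C(C)C (lithium is carried only in 7)
Why: In this Weiler-dianion crossed Claisen condensation the more basic γ-carbanion of 7 attacks the Weinreb amide, whose stable chelated adduct prevents over-addition and releases the diketo ester on quench; both stereocentres of 8 are epimer mixtures that vanish in step 5.

Step 5
Reactants: 8 methyl 2-methoxy-4-methyl-3,5-dioxopentadec-14-enoate
Product: 9 6-(dec-9-en-1-yl)-4-hydroxy-3-methoxy-5-methyl-2H-pyran-2-one
Conditions: DBU (1.5 equiv), toluene, rt to 60 °C, 6 h; then 1 M HCl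
Reagents that add atoms: none
Why: Base-mediated lactonisation, with the C5 enol oxygen attacking the methyl ester and methanol lost, is driven by formation of the aromatic-like pyronate.

Step 6
Reactants: 9 6-(dec-9-en-1-yl)-4-hydroxy-3-methoxy-5-methyl-2H-pyran-2-one
Product: 10 6-(dec-9-en-1-yl)-3,4-dimethoxy-5-methyl-2H-pyran-2-one
Conditions: Me2SO4 (1.3 equiv), K2CO3 (2 equiv), acetone, reflux, 4 h; aq. NH3 quench
Reagents that add atoms: dimethyl sulfate, COS(=O)(=O)OC
Why: Williamson-type O-alkylation of the potassium pyronate with dimethyl sulfate occurs at O-4 and gives the 4-methoxy-2-pyranone rather than the 2-methoxy-4-pyranone.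

Step 7
Reactants: 10 6-(dec-9-en-1-yl)-3,4-dimethoxy-5-methyl-2H-pyran-2-one
Product: 11 3,4-dimethoxy-5-methyl-6-[10-(methylsulfanyl)decyl]-2H-pyran-2-one
Conditions: MeSH (10 equiv, condensed at −20 °C), AIBN (0.1 equiv), degassed toluene, sealed tube, 70 °C, 8 h
Reagents that add atoms: methanethiol, CS
Why: The radical thiol–ene chain adds MeS• to the terminal CH2 (anti-Markovnikov) to give the primary methyl sulfide, while the tetrasubstituted, electron-poor pyranone double bonds add thiyl radicals only reversibly.

**Compound list**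
1 | undec-10-enoic acid | C=CCCCCCCCCC(=O)O | starting material
2 | 1-(undec-10-enoyl)imidazole | C=CCCCCCCCCC(=O)n1ccnc1 | intermediate
3 | N-methoxy-N-methylundec-10-enamide | C=CCCCCCCCCC(=O)N(C)OC | intermediate
4 | methyl 3-oxopentanoate | CCC(=O)CC(=O)OC | starting material
5 | methyl 2-diazo-3-oxopentanoate | CCC(=O)C(=[N+]=[N-])C(=O)OC | intermediate
6 | methyl 2-methoxy-3-oxopentanoate (racemic) | CCC(=O)C(OC)C(=O)OC | intermediate
7 | dilithium bis-enolate (dianion) of 6 | [Li+].[Li+].CC=C([O-])C(OC)=C([O-])OC | intermediate
8 | methyl 2-methoxy-4-methyl-3,5-dioxopentadec-14-enoate (diastereomer/tautomer mixture) | C=CCCCCCCCCC(=O)C(C)C(=O)C(OC)C(=O)OC | intermediate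
9 | 6-(dec-9-en-1-yl)-4-hydroxy-3-methoxy-5-methyl-2H-pyran-2-one | COc1c(O)c(C)c(CCCCCCCCC=C)oc1=O | intermediate
10 | 6-(dec-9-en-1-yl)-3,4-dimethoxy-5-methyl-2H-pyran-2-one | COc1c(OC)c(C)c(CCCCCCCCC=C)oc1=O | intermediate
11 | 3,4-dimethoxy-5-methyl-6-[10-(methylsulfanyl)decyl]-2H-pyran-2-one | COc1c(C)c(CCCCCCCCCCSC)oc(=O)c1OC | target

**Totals:** 7 steps; longest linear sequence 6 steps (4 → 5 → 6 → 8 → 9 → 10 → 11).

**Three steps most likely to fail, with fallbacks**

Step 4 (dianion Claisen acylation): the hindered secondary γ-carbanion may react sluggishly with the Weinreb amide, or the dianion may form incompletely. The fallback sets out from 3 and returns at 8 by an aldol/oxidation sequence. Weinreb amide 3 is reduced with DIBAL-H (THF, −78 °C) to undec-10-enal F1. The dianion 7, made as before, adds to this much more electrophilic aldehyde at −78 °C to give methyl 5-hydroxy-2-methoxy-4-methyl-3-oxopentadec-14-enoate F2 as a diastereomer mixture of no consequence. Dess–Martin periodinane (CH2Cl2, NaHCO3, rt) oxidises the secondary alcohol to diketo ester 8.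

Step 6 (O-methylation): the ambident pyronate, flanked by OMe and Me, may give some 2-methoxy-4-pyranone isomer or react slowly. The fallback sets out from 9 and returns at 10 by a Mitsunobu etherification (MeOH, PPh3, DIAD, THF, 0 °C to rt). Here the acidic 4-OH is methylated under neutral conditions through the pyronate/methoxyphosphonium ion pair instead of by a free alkylating agent. New compounds: none F0.

Step 7 (thiol–ene with gaseous MeSH): the radical chain may be short or incomplete on small scale. The fallback sets out from 10 and returns at 11 by a polar sequence. Hydroboration with 9-BBN (THF, 0 °C to rt) and mild oxidation with NaBO3·4H2O gives 6-(10-hydroxydecyl)-3,4-dimethoxy-5-methyl-2H-pyran-2-one F3. MsCl/Et3N (CH2Cl2, 0 °C) gives 10-(3,4-dimethoxy-5-methyl-2-oxo-2H-pyran-6-yl)decyl methanesulfonate F4. NaSMe (1.05 equiv, DMF, 0 °C) displaces the primary mesylate by SN2 to give 11.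

**Further compounds**
F1 | step 4 | undec-10-enal | C=CCCCCCCCCC=O
F2 | step 4 | methyl 5-hydroxy-2-methoxy-4-methyl-3-oxopentadec-14-enoate (diastereomer mixture) | C=CCCCCCCCCC(O)C(C)C(=O)C(OC)C(=O)OC
F0 | step 6 | none | none
F3 | step 7 | 6-(10-hydroxydecyl)-3,4-dimethoxy-5-methyl-2H-pyran-2-one | COc1c(OC)c(C)c(CCCCCCCCCCO)oc1=O
F4 | step 7 | 10-(3,4-dimethoxy-5-methyl-2-oxo-2H-pyran-6-yl)decyl methanesulfonate | COc1c(OC)c(C)c(CCCCCCCCCCOS(C)(=O)=O)oc1=O
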